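## The problem

The target is a flavone in which every carbon of ring A is substituted: C5 (OH), C6, C7 and C8 (OMe), C8a (O1) and C4a (the C4 carbonyl). Ring A is therefore a hexasubstituted benzene with five oxygens, a pattern no simple commercial arene offers. One of these oxygens, the C5 hydroxyl peri to the C4 carbonyl, must end free while its three neighbours are methyl ethers; most routes reach this by a late selective demethylation among five methoxy groups. Ring C carries a 3-methoxy group, so flavone closures that leave C3–H need an extra oxidation and methylation. Ring B is a symmetric 3',5'-dihydroxy-4'-methoxyphenyl group, and its two phenols need protection that comes off without touching a methyl ether or the 5-OH. There is no stereocentre; the difficulty is regiochemical and sits in ring A.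

The feature that opens the problem is this: C5, C6, C7 and C8 form a contiguous chain of four carbons, each bearing one oxygen, with the C5 and C8 oxygens para to each other. That is the C4O4 skeleton of a squaric ester. The two remaining ring A atoms, C4a=C8a, are the C5=C6 enol-ether double bond of a 4-pyranone (ring C). Ring A can therefore be grown onto a finished ring C by ring expansion of a squarate adduct (Moore rearrangement), in which the cyclobutenone carbonyl becomes the peri C5–OH and the carbinol methyl ether becomes 8-OMe.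

## Retrosynthesis

Target 15 to 14: the two ring B O–H bonds are traced back to O–Si bonds. Triisopropylsilyl ethers are chosen because they carry no aromatic C–H (needed for the borylation that makes 3), tolerate lithium amide, methyl triflate and 140 °C, and leave with fluoride under conditions that touch neither a methyl ether nor the 5-OH.

14 to 11 (key disconnection): the C4a–C5 bond is cut and the C5–C8 bond is re-formed, which folds C5–C8 of ring A back into the four-membered ring of cyclobutenone 11. Against any condensation route this cut removes the whole hexasubstituted benzene in one step. The precursor 11 has no ring A at all, only a 4-pyranone carrying a squarate-derived cyclobutenone at its C6. The forward reaction is a thermal isomerization without reagents. It must open the cyclobutenone with the pyranonyl group turned inward and close the ketene onto pyranone C5. The regiochemistry is fixed by connectivity: the carbinol carbon (OMe) becomes C8 next to C8a–O1, and the ketene carbon becomes C5 (OH) next to C4a.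

11 to 7 and 8: the C8–C8a bond (pyranone C6 to cyclobutenone C4) and the O–CH3 bond of the carbinol are cut, giving pyranone 7, dimethyl squarate 8 and a methylating agent. Pyranone C6 of 7 corresponds to flavone C8a and pyranone C5 to C4a. The alternative attachment through pyranone C5 would place the carbinol oxygen at C5 and the free phenol at C8, which would need a removable group and a later methylation, so it is rejected. The forward step needs selective metalation of 7 at C6–H (α to the ring oxygen) to give 9, 1,2-addition to the symmetric dione 8 (no regiochemical question) to give alkoxide 10, and O-methylation.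

7 to 6 and 3: the C2–C1' biaryl-type bond is cut (Suzuki–Miyaura coupling). Building the pyranone from an aryl ketone or by an Achmatowicz sequence would cost several more steps. Here both partners are two steps from commercial materials, and 6 is a vinylogous acyl bromide, an excellent electrophile.

6 to 5 to 4: the O–CH3 bond and then the C2–Br bond are cut, leading to 3-hydroxy-4H-pyran-4-one 4, whose enolic hydroxyl directs bromination to the adjacent C2.

3 to 2 to 1: the C–B bond is cut (sterically controlled C–H borylation at the only position of 2 without an ortho substituent), then the two O–Si bonds, leading to 2-methoxyresorcinol 1. This installs the ring B handle para to the methoxy group without any directing-group manipulation.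

## Roads not taken

Alternative 1: the obvious cut is through ring C (O1–C2 and C2–C3). Aldol condensation of the pentaoxygenated acetophenone A1 with benzaldehyde A2 would give chalcone A3, and Algar–Flynn–Oyamada oxidation would give flavonol A4. 3-O-Methylation, selective 5-O-demethylation and debenzylation would follow. The chosen plan is better for three reasons:
- A1 is itself a hexasubstituted benzene that must be built by stepwise oxygenation of a simpler phenol, so the ring A problem is moved, not solved.
- Chalcones with a 6'-alkoxy group are diverted in the oxidative cyclization toward 5-exo closure.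
- The 5-OH would have to be uncovered at the end from one of five methoxy groups, with the 3-OMe at risk.

Alternative 2: cut the C6–O and C8–O bonds and oxygenate ring A late. A 5,7-dihydroxy-3-methoxyflavone A5 would be dibrominated to A6, followed by twofold copper-mediated methoxylation and selective 7-O-methylation. The chosen plan is better because electrophilic bromination cannot distinguish C6/C8 from the equally activated C2'/C6' of ring B. A double methoxylation at two positions flanked by oxygen substituents competes with reduction, and two further selectivity problems (7-OH against 5-OH) are added without any gain in convergence.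

Alternative 3: build ring A by a Dötz benzannulation. The pyranonyl methoxycarbene chromium complex A7 (from lithiated 7) would react with dimethoxyethyne A8; the carbene methoxy becomes 8-OMe and the inserted CO becomes 5-OH. The logic is the same as in the chosen plan, but A8 is not a practical reagent (small dialkoxyalkynes are thermally labile and polymerize), and a stoichiometric chromium complex would have to be carried on a Lewis-basic pyranone. The squaric ester delivers the same C4O4 array as a stable solid in a metal-free thermal step.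

Key step: step 7

Assumption: 1, 4 and 8 are bought. Compound 11 and the transient 13 each hold one stereocentre, formed racemic and destroyed on aromatization, so the achiral target needs no stereocontrol.

## Route

Step 1
Reactants: 1 2-methoxybenzene-1,3-diol (2-methoxyresorcinol)
Product: 2 2-methoxy-1,3-bis(triisopropylsilyloxy)benzene
Conditions: TIPSCl, imidazole, DMF, 25 to 50 °C
Reagents that add atoms: chlorotri(propan-2-yl)silane, CC(C)[Si](Cl)(C(C)C)C(C)C
Why: Standard imidazole-promoted O-silylation of phenols; the silyl ethers carry no aromatic C–H of their own, tolerate lithium amide, MeOTf and 140 °C, and are removed by fluoride at the end.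

Step 2
Reactants: 2 2-methoxy-1,3-bis(triisopropylsilyloxy)benzene
Product: 3 2-[4-methoxy-3,5-bis(triisopropylsilyloxy)phenyl]-4,4,5,5-tetramethyl-1,3,2-dioxaborolane
Conditions: B2pin2, [Ir(OMe)(cod)]2 (cat.), 4,4'-di-tert-butyl-2,2'-bipyridine (cat.), THF, 80 °C
Reagents that add atoms: bis(pinacolato)diboron, CC1(C)OB(OC1(C)C)B1OC(C)(C)C(C)(C)O1
Why: Iridium-catalysed aromatic C–H borylation is governed by sterics; C4–H and C6–H each lie ortho to a bulky silyloxy group, so only C5–H, flanked by two hydrogens, should react, placing boron para to the methoxy group as ring B requires.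

Step 3
Reactants: 4 3-hydroxy-4H-pyran-4-one
Product: 5 2-bromo-3-hydroxy-4H-pyran-4-one
Conditions: NBS (1 equiv), MeCN, 0 to 25 °C
Reagents that add atoms: N-bromosuccinimide, O=C1CCC(=O)N1Br
Why: Electrophilic bromination of the phenol-like enol occurs at C2, ortho to the hydroxyl, the same site at which 3-hydroxy-4-pyranones undergo aldol and Mannich reactions; one equivalent at low temperature limits dibromination.

Step 4
Reactants: 5 2-bromo-3-hydroxy-4H-pyran-4-one
Product: 6 2-bromo-3-methoxy-4H-pyran-4-one
Conditions: MeI, K2CO3, acetone, 40 °C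
Reagents that add atoms: iodomethane, CI
Why: Williamson O-methylation of the acidic enolic hydroxyl, the usual way to 3-methoxy-4-pyranones; the mild carbonate base should leave the vinylogous acyl bromide intact.

Step 5
Reactants: 6 2-bromo-3-methoxy-4H-pyran-4-one; 3 2-[4-methoxy-3,5-bis(triisopropylsilyloxy)phenyl]-4,4,5,5-tetramethyl-1,3,2-dioxaborolane
Product: 7 3-methoxy-2-[4-methoxy-3,5-bis(triisopropylsilyloxy)phenyl]-4H-pyran-4-one
Conditions: Pd(dppf)Cl2 (cat.), K3PO4, 1,4-dioxane/H2O, 70 °C
Reagents that add atoms: none
Why: Suzuki–Miyaura coupling; the C2–Br bond of 6 is a vinylogous acyl bromide that adds readily to zerovalent palladium, the boronate is unhindered, and phosphate at moderate temperature should spare the silyl ethers and the pyranone ring.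

Step 6
Reactants: 7 3-methoxy-2-[4-methoxy-3,5-bis(triisopropylsilyloxy)phenyl]-4H-pyran-4-one; 8 3,4-dimethoxycyclobut-3-ene-1,2-dione (dimethyl squarate)
Product: 11 2,3,4-trimethoxy-4-{5-methoxy-6-[4-methoxy-3,5-bis(triisopropylsilyloxy)phenyl]-4-oxo-4H-pyran-2-yl}cyclobut-2-en-1-one (racemic), via 6-lithiopyranone 9 (not isolated), via lithium alkoxide 10 (not isolated)
Conditions: LiTMP (lithium 2,2,6,6-tetramethylpiperidide, from TMPH and n-BuLi), THF, −78 °C; then added to 8, THF, −78 °C; then MeOTf, −78 to 0 °C
Reagents that add atoms: methyl trifluoromethanesulfonate, COS(=O)(=O)C(F)(F)F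
Why: Deprotonative lithiation by the hindered amide at C6–H of the pyranone, the sp2 C–H α to the ring oxygen (the site metalated by TMP bases in chromones, 4-pyranones and β-alkoxyacrylates), gives 9, which has no leaving group β to the carbanion and so cannot fragment. 1,2-Addition to one of the two equivalent carbonyls of 8 is the standard entry to 4-substituted squarate adducts, and alkoxide 10 is far more nucleophilic than the pyranone carbonyl, so MeOTf should methylate it first; the new quaternary stereocentre is racemic and is erased in step 7.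

Step 7
Reactants: 11 2,3,4-trimethoxy-4-{5-methoxy-6-[4-methoxy-3,5-bis(triisopropylsilyloxy)phenyl]-4-oxo-4H-pyran-2-yl}cyclobut-2-en-1-one
Product: 14 5-hydroxy-3,6,7,8-tetramethoxy-2-[4-methoxy-3,5-bis(triisopropylsilyloxy)phenyl]-4H-chromen-4-one, via dienylketene 12 (not isolated), via cyclohexadienone 13 (not isolated)
Conditions: p-xylene (degassed, dilute), reflux (about 140 °C), argon
Reagents that add atoms: none
Why: Moore rearrangement: thermal conrotatory 4π opening of the cyclobutenone C1–C4 bond gives dienylketene 12. By the torquoselectivity of this opening the C4 methoxy donor rotates outward, so the pyranonyl group turns inward and lies cis to the ketene. A 6π electrocyclization then joins the electrophilic ketene carbon to the nucleophilic pyranone C5 (β-carbon of the ring enol ether), closing the six-membered carbocyclic ring A as dienone 13. The hydrogen at C4a of 13 lies between two carbonyls and enolizes irreversibly to the aromatic, hydrogen-bonded 5-hydroxyl, which pulls the reversible ring opening forward. The closest known reaction type is the ring expansion of 4-alkenyl- and 4-heteroaryl-4-alkoxycyclobutenones derived from squaric esters to p-alkoxyphenols, including α-oxygenated alkenyl groups such as 2-dihydropyranyl and 2-furyl. No stereocentre remains, since the centre of 11 and C4a of 13 are both lost on aromatization. The only selectivity needed is regiochemical and is fixed by connectivity: the carbon that bore the pyranonyl group and OMe must become C8 next to C8a–O1 and the ketene carbon must become C5 next to C4a, so the 5-OH/8-OMe distinction is built in, and the methyl ether also blocks the lactonization open to a free C4 hydroxyl. High dilution and exclusion of oxygen are meant to suppress ketene dimerization and oxidation of the p-methoxyphenol.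

Step 8
Reactants: 14 5-hydroxy-3,6,7,8-tetramethoxy-2-[4-methoxy-3,5-bis(triisopropylsilyloxy)phenyl]-4H-chromen-4-one
Product: 15 5,3',5'-trihydroxy-3,6,7,8,4'-pentamethoxyflavone (target)
Conditions: Bu4NF, AcOH, THF, 0 °C
Reagents that add atoms: none
Why: Fluoride-induced cleavage of the two aryl silyl ethers; acetic acid buffers the phenoxides so the electron-rich product is not held under strongly basic conditions, and no methyl ether or the chelated 5-OH is affected.

## Compound list

1 | 2-methoxybenzene-1,3-diol | COc1c(O)cccc1O | starting material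
2 | 2-methoxy-1,3-bis(triisopropylsilyloxy)benzene | COc1c(O[Si](C(C)C)(C(C)C)C(C)C)cccc1O[Si](C(C)C)(C(C)C)C(C)C | intermediate
3 | 2-[4-methoxy-3,5-bis(triisopropylsilyloxy)phenyl]-4,4,5,5-tetramethyl-1,3,2-dioxaborolane | COc1c(O[Si](C(C)C)(C(C)C)C(C)C)cc(B2OC(C)(C)C(C)(C)O2)cc1O[Si](C(C)C)(C(C)C)C(C)C | intermediate
4 | 3-hydroxy-4H-pyran-4-one | O=c1ccocc1O | starting material
5 | 2-bromo-3-hydroxy-4H-pyran-4-one | O=c1ccoc(Br)c1O | intermediate
6 | 2-bromo-3-methoxy-4H-pyran-4-one | COc1c(Br)occc1=O | intermediate
7 | 3-methoxy-2-[4-methoxy-3,5-bis(triisopropylsilyloxy)phenyl]-4H-pyran-4-one | COc1c(O[Si](C(C)C)(C(C)C)C(C)C)cc(-c2occc(=O)c2OC)cc1O[Si](C(C)C)(C(C)C)C(C)C | intermediate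
8 | 3,4-dimethoxycyclobut-3-ene-1,2-dione (dimethyl squarate) | COC1=C(OC)C(=O)C1=O | starting material
9 | {5-methoxy-6-[4-methoxy-3,5-bis(triisopropylsilyloxy)phenyl]-4-oxo-4H-pyran-2-yl}lithium | COc1c(-c2cc(O[Si](C(C)C)(C(C)C)C(C)C)c(OC)c(O[Si](C(C)C)(C(C)C)C(C)C)c2)oc([Li])cc1=O | intermediate
10 | lithium 2,3-dimethoxy-1-{5-methoxy-6-[4-methoxy-3,5-bis(triisopropylsilyloxy)phenyl]-4-oxo-4H-pyran-2-yl}-4-oxocyclobut-2-en-1-olate (racemic) | COC1=C(OC)C(O[Li])(c2cc(=O)c(OC)c(-c3cc(O[Si](C(C)C)(C(C)C)C(C)C)c(OC)c(O[Si](C(C)C)(C(C)C)C(C)C)c3)o2)C1=O | intermediate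
11 | 2,3,4-trimethoxy-4-{5-methoxy-6-[4-methoxy-3,5-bis(triisopropylsilyloxy)phenyl]-4-oxo-4H-pyran-2-yl}cyclobut-2-en-1-one (racemic) | COC1=C(OC)C(OC)(c2cc(=O)c(OC)c(-c3cc(O[Si](C(C)C)(C(C)C)C(C)C)c(OC)c(O[Si](C(C)C)(C(C)C)C(C)C)c3)o2)C1=O | intermediate
12 | (3Z)-2,3,4-trimethoxy-4-{5-methoxy-6-[4-methoxy-3,5-bis(triisopropylsilyloxy)phenyl]-4-oxo-4H-pyran-2-yl}buta-1,3-dien-1-one (dienylketene) | O=C=C(OC)/C(OC)=C(/OC)c1cc(=O)c(OC)c(-c2cc(O[Si](C(C)C)(C(C)C)C(C)C)c(OC)c(O[Si](C(C)C)(C(C)C)C(C)C)c2)o1 | intermediate
13 | 3,6,7,8-tetramethoxy-2-[4-methoxy-3,5-bis(triisopropylsilyloxy)phenyl]-4aH-chromene-4,5-dione (racemic) | COC1=C(OC)C(OC)=C2OC(c3cc(O[Si](C(C)C)(C(C)C)C(C)C)c(OC)c(O[Si](C(C)C)(C(C)C)C(C)C)c3)=C(OC)C(=O)C2C1=O | intermediate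
14 | 5-hydroxy-3,6,7,8-tetramethoxy-2-[4-methoxy-3,5-bis(triisopropylsilyloxy)phenyl]-4H-chromen-4-one | COc1c(O[Si](C(C)C)(C(C)C)C(C)C)cc(-c2oc3c(OC)c(OC)c(OC)c(O)c3c(=O)c2OC)cc1O[Si](C(C)C)(C(C)C)C(C)C | intermediate
15 | 5,3',5'-trihydroxy-3,6,7,8,4'-pentamethoxyflavone | COc1c(O)cc(-c2oc3c(OC)c(OC)c(OC)c(O)c3c(=O)c2OC)cc1O | target

## Step count and risks

Total: 8 steps. Longest linear sequence: 6 steps (4 to 15 through steps 3–8; the branch from 1 through steps 1, 2, 5–8 is equally long).

Least certain steps:

**Step 7 (key step).** The closure of ketene 12 onto pyranone C5 may be slow, because C5 is also the α-carbon of the cross-conjugated carbonyl and is less nucleophilic than the terminus of a simple enol ether. Ketene dimerization or decomposition at 140 °C could then compete.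

Fallback (sets out from 8, returns at 14): ring A would be made first on the best precedented 2π partner and ring C afterwards.
- Ethyl vinyl ether is lithiated at its α-carbon (t-BuLi, THF, −78 to 0 °C) and added to 8; MeOTf then gives 4-(1-ethoxyethenyl)-2,3,4-trimethoxycyclobut-2-en-1-one F1.
- Heating in toluene would give 5-ethoxy-2,3,4-trimethoxyphenol F2.
- Hoesch acylation at its only free ring position (methoxyacetonitrile, ZnCl2, HCl, Et2O; then hot water) would give 1-(2-ethoxy-6-hydroxy-3,4,5-trimethoxyphenyl)-2-methoxyethan-1-one F3.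
- Condensation with DMF dimethyl acetal and acid-induced closure would give 5-ethoxy-3,6,7,8-tetramethoxy-4H-chromen-4-one F4.
- Zincation of its only ring C–H (C2) with TMPZnCl·LiCl and iodinolysis would give 5-ethoxy-2-iodo-3,6,7,8-tetramethoxy-4H-chromen-4-one F5.
- Suzuki–Miyaura coupling with 3 would give 5-ethoxy-3,6,7,8-tetramethoxy-2-[4-methoxy-3,5-bis(triisopropylsilyloxy)phenyl]-4H-chromen-4-one F6.
- BCl3 (CH2Cl2, −78 °C) would cleave only the ether peri to the C4 carbonyl through the boron chelate and give 14.

**Step 6.** Three things may go wrong: lithium-directed deprotonation at C5 (next to the carbonyl) in place of C6; addition of 9 to the electrophilic C6 of unreacted 7; and O-methylation of the pyranone carbonyl by MeOTf.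

Fallback (sets out from 7, returns at 11): the site of the carbanion would be fixed by a halogen, and the methylation done under neutral conditions.
- Zincation of 7 with TMPZnCl·LiCl without added Lewis acid (conditions that metalate chromones and 4-pyranones next to the ring oxygen and give a species inert to self-addition) and iodinolysis would give 2-iodo-5-methoxy-6-[4-methoxy-3,5-bis(triisopropylsilyloxy)phenyl]-4H-pyran-4-one F7.
- Iodine–magnesium exchange (iPrMgCl·LiCl, THF, −40 °C) would give chloro{5-methoxy-6-[4-methoxy-3,5-bis(triisopropylsilyloxy)phenyl]-4-oxo-4H-pyran-2-yl}magnesium F8.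
- Addition of F8 to 8 and aqueous work-up would give 4-hydroxy-2,3-dimethoxy-4-{5-methoxy-6-[4-methoxy-3,5-bis(triisopropylsilyloxy)phenyl]-4-oxo-4H-pyran-2-yl}cyclobut-2-en-1-one F9.
- MeI and Ag2O would convert F9 into 11.

**Step 5.** Three things may go wrong: attack of hydroxide or phosphate at C2 or C6 of the bromopyranone (ring opening, or hydrolysis of the C–Br bond); protodeboronation of the electron-rich boronate; and partial loss of the silyl groups.

Fallback (sets out from 3 and 6, returns at 7): the polarity of the coupling would be reversed and the aqueous base avoided.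
- Copper-mediated bromodeboronation of 3 (CuBr2, MeOH/H2O, 80 °C) would give 5-bromo-2-methoxy-1,3-bis(triisopropylsilyloxy)benzene F10.
- Insertion of zinc into the activated C–Br bond of 6 (Zn dust, LiCl, THF, 25 °C) would give bromo(3-methoxy-4-oxo-4H-pyran-2-yl)zinc F11.
- Negishi coupling of F10 and F11 (Pd(OAc)2, SPhos, THF, 50 °C) would give 7.

## Further compounds

F1 | step 7 | 4-(1-ethoxyethenyl)-2,3,4-trimethoxycyclobut-2-en-1-one (racemic) | CCOC(=C)C1(OC)C(OC)=C(OC)C1=O
F2 | step 7 | 5-ethoxy-2,3,4-trimethoxyphenol | CCOc1cc(O)c(OC)c(OC)c1OC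
F3 | step 7 | 1-(2-ethoxy-6-hydroxy-3,4,5-trimethoxyphenyl)-2-methoxyethan-1-one | CCOc1c(OC)c(OC)c(OC)c(O)c1C(=O)COC
F4 | step 7 | 5-ethoxy-3,6,7,8-tetramethoxy-4H-chromen-4-one | CCOc1c(OC)c(OC)c(OC)c2occ(OC)c(=O)c12
F5 | step 7 | 5-ethoxy-2-iodo-3,6,7,8-tetramethoxy-4H-chromen-4-one | CCOc1c(OC)c(OC)c(OC)c2oc(I)c(OC)c(=O)c12
F6 | step 7 | 5-ethoxy-3,6,7,8-tetramethoxy-2-[4-methoxy-3,5-bis(triisopropylsilyloxy)phenyl]-4H-chromen-4-one | CCOc1c(OC)c(OC)c(OC)c2oc(-c3cc(O[Si](C(C)C)(C(C)C)C(C)C)c(OC)c(O[Si](C(C)C)(C(C)C)C(C)C)c3)c(OC)c(=O)c12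
F7 | step 6 | 2-iodo-5-methoxy-6-[4-methoxy-3,5-bis(triisopropylsilyloxy)phenyl]-4H-pyran-4-one | COc1c(O[Si](C(C)C)(C(C)C)C(C)C)cc(-c2oc(I)cc(=O)c2OC)cc1O[Si](C(C)C)(C(C)C)C(C)C
F8 | step 6 | chloro{5-methoxy-6-[4-methoxy-3,5-bis(triisopropylsilyloxy)phenyl]-4-oxo-4H-pyran-2-yl}magnesium | COc1c(O[Si](C(C)C)(C(C)C)C(C)C)cc(-c2oc([Mg]Cl)cc(=O)c2OC)cc1O[Si](C(C)C)(C(C)C)C(C)C
F9 | step 6 | 4-hydroxy-2,3-dimethoxy-4-{5-methoxy-6-[4-methoxy-3,5-bis(triisopropylsilyloxy)phenyl]-4-oxo-4H-pyran-2-yl}cyclobut-2-en-1-one (racemic) | COC1=C(OC)C(O)(c2cc(=O)c(OC)c(-c3cc(O[Si](C(C)C)(C(C)C)C(C)C)c(OC)c(O[Si](C(C)C)(C(C)C)C(C)C)c3)o2)C1=O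
F10 | step 5 | 5-bromo-2-methoxy-1,3-bis(triisopropylsilyloxy)benzene | COc1c(O[Si](C(C)C)(C(C)C)C(C)C)cc(Br)cc1O[Si](C(C)C)(C(C)C)C(C)C
F11 | step 5 | bromo(3-methoxy-4-oxo-4H-pyran-2-yl)zinc | COc1c([Zn]Br)occc1=O
A1 | alternative 1 | 1-(2-hydroxy-3,4,5,6-tetramethoxyphenyl)ethan-1-one | CC(=O)c1c(O)c(OC)c(OC)c(OC)c1OC
A2 | alternative 1 | 3,5-bis(benzyloxy)-4-methoxybenzaldehyde | COc1c(OCc2ccccc2)cc(C=O)cc1OCc1ccccc1
A3 | alternative 1 | (E)-3-[3,5-bis(benzyloxy)-4-methoxyphenyl]-1-(2-hydroxy-3,4,5,6-tetramethoxyphenyl)prop-2-en-1-one | COc1c(OCc2ccccc2)cc(/C=C/C(=O)c2c(O)c(OC)c(OC)c(OC)c2OC)cc1OCc1ccccc1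
A4 | alternative 1 | 2-[3,5-bis(benzyloxy)-4-methoxyphenyl]-3-hydroxy-5,6,7,8-tetramethoxy-4H-chromen-4-one | COc1c(OCc2ccccc2)cc(-c2oc3c(OC)c(OC)c(OC)c(OC)c3c(=O)c2O)cc1OCc1ccccc1
A5 | alternative 2 | 2-[3,5-bis(benzyloxy)-4-methoxyphenyl]-5,7-dihydroxy-3-methoxy-4H-chromen-4-one | COc1c(OCc2ccccc2)cc(-c2oc3cc(O)cc(O)c3c(=O)c2OC)cc1OCc1ccccc1
A6 | alternative 2 | 2-[3,5-bis(benzyloxy)-4-methoxyphenyl]-6,8-dibromo-5,7-dihydroxy-3-methoxy-4H-chromen-4-one | COc1c(OCc2ccccc2)cc(-c2oc3c(Br)c(O)c(Br)c(O)c3c(=O)c2OC)cc1OCc1ccccc1
A7 | alternative 3 | pentacarbonyl[methoxy{5-methoxy-6-[4-methoxy-3,5-bis(triisopropylsilyloxy)phenyl]-4-oxo-4H-pyran-2-yl}methylidene]chromium | COC(c1cc(=O)c(OC)c(-c2cc(O[Si](C(C)C)(C(C)C)C(C)C)c(OC)c(O[Si](C(C)C)(C(C)C)C(C)C)c2)o1)=[Cr](=C=O)(=C=O)(=C=O)(=C=O)=C=O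
A8 | alternative 3 | 1,2-dimethoxyethyne | COC#COC
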